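## Plan

- **Labels.** Ring A is the methoxy ring (a1 carries the 2-oxoheptyl CH2, a3 OMe, a5 the ether O, a6 the ester C=O). Ring B is the phenol ring (b1 O of the seven-membered ester, b2 H, b3 OH, b4 δ-lactone C=O, b5 benzylic CH2, b6 ether O).
- **Cuts.** The depsidone is opened at C(=O)–O(b1) and at C(a5)–O(b6), which frees a ring A aryl bromide. The acylal C–O bonds and the CH2(b5)–C(spiro) bond free an (R)-δ-lactone. Ring B itself is cut at b1–b2, b3–b4 and b1–b6.
- **Enabling feature.** Ring B has five substituents, with O(b1) and O(b3) meta and only b2 bearing H. Carbons b1, b4, b5, b6 are therefore the four carbons of an ester-bearing vinylketene (from an α-diazo-β-keto ester), and b2, b3 are those of a silyloxyethyne.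
- **Forward order.** Ring B is made first (Wolff/ynol-ether benzannulation). Lateral acylation follows, then the δ-lactone and tetrahydropyran rings close together under acid, then the Ullmann diaryl ether, the seven-membered lactone and ketone release.
- **Stereochemistry.** C6' (R) comes from (R)-propylene oxide; the spiro centre (3S) is set by acid equilibration of the acylal.

Key step: step 6

Assumption: the (3S) spiro-acylal is the thermodynamic epimer for a (6'R) methyl group (chair tetrahydropyran, methyl equatorial, acyloxy oxygen axial), so acid equilibration should suffice to set it.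

## Route

Step 1
Reactants: 1 ethyl 2-formylpropanoate
Product: 2 ethyl (E)-3-[(4-methoxybenzyl)oxy]-2-methylacrylate
Conditions: PMBCl, Cs2CO3, DMF, 0 °C → rt
Reagents that add atoms: 4-methoxybenzyl chloride, COc1ccc(CCl)cc1
Why: O-alkylation of the caesium enolate of an α-formyl ester in a dipolar aprotic solvent (the usual β-alkoxyacrylate synthesis) should give the enol ether, the (E)-isomer with the ether oxygen trans to the ester being the thermodynamic one.

Step 2
Reactants: 2 ethyl (E)-3-[(4-methoxybenzyl)oxy]-2-methylacrylate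
Product: 3 (E)-3-[(4-methoxybenzyl)oxy]-2-methylacrylic acid
Conditions: LiOH, THF/H2O, 40 °C; 1 M HCl to pH 4, 0 °C
Reagents that add atoms: lithium hydroxide, [Li+].[OH-]
Why: Saponification of the vinylogous carbonate ester leaves the enol ether untouched, and the mild acidification spares the PMB group.

Step 3
Reactants: 3 (E)-3-[(4-methoxybenzyl)oxy]-2-methylacrylic acid; 4 tert-butyl acetate
Product: 7 tert-butyl (E)-5-[(4-methoxybenzyl)oxy]-4-methyl-3-oxopent-4-enoate, via acyl imidazole 5 (not isolated), via lithium ester enolate 6 (not isolated)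
Conditions: CDI, THF, rt; then added to 4/LDA (3 equiv each), THF, −78 °C; aq. NH4Cl
Reagents that add atoms: none
Why: Crossed Claisen condensation of an acyl imidazole with excess lithium tert-butyl acetate is a standard β-keto ester synthesis, the hard enolate attacking the acyl carbon and not the β-alkoxy position.

Step 4
Reactants: 7 tert-butyl (E)-5-[(4-methoxybenzyl)oxy]-4-methyl-3-oxopent-4-enoate
Product: 8 tert-butyl (E)-2-diazo-5-[(4-methoxybenzyl)oxy]-4-methyl-3-oxopent-4-enoate
Conditions: 4-acetamidobenzenesulfonyl azide, Et3N, MeCN, 0 °C → rt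
Reagents that add atoms: 4-acetamidobenzenesulfonyl azide, CC(=O)Nc1ccc(cc1)S(=O)(=O)N=[N+]=[N-]
Why: Regitz diazo transfer to the active methylene group of a β-keto ester.

Step 5
Reactants: 9 acetylene
Product: 12 (triisopropylsilyloxy)ethyne, via lithium acetylide 10 (not isolated), via lithium ethynolate 11 (not isolated)
Conditions: n-BuLi, THF, −78 °C; t-BuOOLi (from t-BuOOH, LiHMDS), −78 → −30 °C; TIPSOTf, −78 °C
Reagents that add atoms: tert-butyl hydroperoxide (used as its lithium salt), CC(C)(C)OO; triisopropylsilyl trifluoromethanesulfonate, CC(C)[Si](C(C)C)(C(C)C)OS(=O)(=O)C(F)(F)F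
Why: Oxidation of a lithium acetylide with lithium tert-butyl peroxide gives the lithium ynolate, which a bulky silyl triflate should silylate on oxygen to give the silyl ynol ether.

Step 6
Reactants: 8 tert-butyl (E)-2-diazo-5-[(4-methoxybenzyl)oxy]-4-methyl-3-oxopent-4-enoate; 12 (triisopropylsilyloxy)ethyne
Product: 17 tert-butyl 4-hydroxy-3-[(4-methoxybenzyl)oxy]-2-methyl-6-(triisopropylsilyloxy)benzoate, via vinylketene 13 (not isolated), via cyclobutenone 14 (not isolated), via dienylketene 15 (not isolated), via cyclohexadienone 16 (not isolated)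
Conditions: 12 (2 equiv), ClCH2CH2Cl (degassed), hν (254 nm, quartz), rt; then 80 °C
Reagents that add atoms: none
Why: Proposed new method: light expels N2 from 8 and the alkenyl group shifts from the ketone carbon to the carbene carbon (Wolff rearrangement) to give the ester-bearing vinylketene 13, whose electrophilic C=O carbon is attacked by the CH carbon of the donor-polarised ynol ether 12, so that a [2+2] cycloaddition across the ketene C=C gives cyclobutenone 14 (bonds b1–b2 and b3–b4). Reversible 4π electrocyclic opening of 14 gives dienylketene 15, and ring B closes by a thermal disrotatory 6π electrocyclisation between the ketene carbon b1 and the PMBO-bearing alkene carbon b6; enolisation of dienone 16 then gives phenol 17, and no stereocentre remains. The closest known reaction type is the photochemical Wolff/ynol-ether benzannulation of α-diazo enones that carry hydrogen, alkyl or silyl on the diazo carbon, which gives resorcinol monoethers; an ester on that carbon has not been used. The step needs the [2+2] regiochemistry that joins the silyloxy carbon to the ketene α-carbon, which the polarity of 12 secures, and it needs addition at the ketene C=C to outrun hetero-[4+2] capture through the ester C=O, which the bulky tert-butyl ester and the excess of 12 are chosen to favour. The (E)-enol ether keeps the PMBO group on the outside of the closing triene, and because the cyclobutenone opening is reversible the rotamer with the ester turned inward can return and reopen.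

Step 7
Reactants: 17 tert-butyl 4-hydroxy-3-[(4-methoxybenzyl)oxy]-2-methyl-6-(triisopropylsilyloxy)benzoate
Product: 19 tert-butyl 4,6-bis(benzyloxy)-3-[(4-methoxybenzyl)oxy]-2-methylbenzoate, via diphenol 18 (not isolated)
Conditions: TBAF, THF, 0 °C; then BnBr, K2CO3, DMF, 50 °C
Reagents that add atoms: benzyl bromide, BrCc1ccccc1
Why: Fluoride cleaves the aryl silyl ether and Williamson benzylation of both phenols follows in the same flask, so that O(b1) and O(b3) carry base-stable groups that later leave together with the ring A benzyl ester.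

Step 8
Reactants: 20 (R)-propylene oxide; 21 ethyl propiolate
Product: 23 ethyl (R)-5-hydroxyhex-2-ynoate, via lithiated ethyl propiolate 22 (not isolated)
Conditions: 21, n-BuLi, THF, −78 °C; BF3·OEt2; then 20, −78 °C
Reagents that add atoms: none
Why: BF3-mediated opening of the epoxide at its CH2 terminus by a lithium acetylide leaves the stereocentre untouched, so it stays (R).

Step 9
Reactants: 23 ethyl (R)-5-hydroxyhex-2-ynoate
Product: 25 (R)-6-methyltetrahydro-2H-pyran-2-one, via hydroxy ester 24 (not isolated)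
Conditions: H2 (1 atm), Pd/C, EtOAc, rt; then p-TsOH·H2O (cat.), CH2Cl2, rt
Reagents that add atoms: none
Why: Catalytic hydrogenation of the alkyne followed by acid-catalysed lactonisation of the δ-hydroxy ester.

Step 10
Reactants: 19 tert-butyl 4,6-bis(benzyloxy)-3-[(4-methoxybenzyl)oxy]-2-methylbenzoate; 25 (R)-6-methyltetrahydro-2H-pyran-2-one
Product: 27 tert-butyl 4,6-bis(benzyloxy)-2-[(6R)-6-hydroxy-2-oxoheptyl]-3-[(4-methoxybenzyl)oxy]benzoate, via benzylic lithium compound 26 (not isolated)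
Conditions: LDA (1.1 equiv), THF, −78 °C; then 25, −78 °C; AcOH, −78 °C
Reagents that add atoms: none
Why: Lateral lithiation of an ortho-toluate (the tert-butyl ester prevents self-condensation) and C-acylation by the lactone should give the δ-hydroxy ketone, the lactolate adduct surviving at −78 °C until the quench and the carbinol centre keeping the (R) configuration of 25.

Step 11
Reactants: 27 tert-butyl 4,6-bis(benzyloxy)-2-[(6R)-6-hydroxy-2-oxoheptyl]-3-[(4-methoxybenzyl)oxy]benzoate
Product: 29 (3S,6'R)-6,8-bis(benzyloxy)-5-hydroxy-6'-methyl-3',4',5',6'-tetrahydrospiro[isochromane-3,2'-pyran]-1-one, via deprotected keto acid 28 (not isolated)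
Conditions: TFA/CH2Cl2 (1:4), anisole (10 equiv), 0 °C → rt
Reagents that add atoms: none
Why: Acidolysis removes the tert-butyl ester and the PMB ether (cation trapped by anisole), and the freed acid, ketone and alcohol condense by acid-catalysed spiroketalisation; reversible ionisation of the acylal C–O bond should give the thermodynamic (3S) centre, with the acyloxy oxygen axial on a chair tetrahydropyran whose (6'R) methyl group is equatorial.

Step 12
Reactants: 30 1-bromo-3-methoxy-5-methylbenzene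
Product: 31 1-bromo-2-iodo-5-methoxy-3-methylbenzene
Conditions: NIS, TFA (cat.), MeCN, rt
Reagents that add atoms: N-iodosuccinimide, O=C1CCC(=O)N1I
Why: Electrophilic iodination of an anisole with NIS goes para to the methoxy group, here the position between bromine and methyl.

Step 13
Reactants: 31 1-bromo-2-iodo-5-methoxy-3-methylbenzene
Product: 33 benzyl 2-bromo-4-methoxy-6-methylbenzoate, via aryl Grignard reagent 32 (not isolated)
Conditions: iPrMgCl·LiCl, THF, −20 °C; then ClCO2Bn, −20 → 0 °C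
Reagents that add atoms: benzyl chloroformate, O=C(Cl)OCc1ccccc1
Why: Iodine–magnesium exchange is selective for iodine over bromine, and the hindered aryl Grignard reagent is acylated once by the chloroformate to give the benzyl ester.

Step 14
Reactants: 33 benzyl 2-bromo-4-methoxy-6-methylbenzoate; 34 N-methoxy-N-methylhexanamide
Product: 36 benzyl 2-bromo-4-methoxy-6-(2-oxoheptyl)benzoate, via benzylic lithium compound 35 (not isolated)
Conditions: LDA, THF, −78 °C; then 34, −78 → −40 °C; aq. NH4Cl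
Reagents that add atoms: none
Why: Lateral lithiation of the ortho-toluate and acylation by a Weinreb amide, whose chelated tetrahedral adduct prevents over-addition.

Step 15
Reactants: 36 benzyl 2-bromo-4-methoxy-6-(2-oxoheptyl)benzoate
Product: 37 benzyl 2-bromo-4-methoxy-6-[(2-pentyl-1,3-dioxolan-2-yl)methyl]benzoate
Conditions: TMSOCH2CH2OTMS, TMSOTf (cat.), CH2Cl2, −78 → −20 °C; pyridine quench
Reagents that add atoms: 1,2-bis(trimethylsilyloxy)ethane, C[Si](C)(C)OCCO[Si](C)(C)C
Why: Silyl-triflate-catalysed ketalisation with the bis-silyl ether of ethylene glycol runs cold and aprotic, so enol lactonisation of the keto ester to an isocoumarin is avoided.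

Step 16
Reactants: 29 spiro-acylal phenol; 37 ring A bromide (ketal, benzyl ester)
Product: 38 benzyl 2-{[(3S,6'R)-6,8-bis(benzyloxy)-6'-methyl-1-oxo-3',4',5',6'-tetrahydrospiro[isochromane-3,2'-pyran]-5-yl]oxy}-4-methoxy-6-[(2-pentyl-1,3-dioxolan-2-yl)methyl]benzoate
Conditions: CuI (cat.), picolinic acid (cat.), K3PO4, DMSO, 90 °C
Reagents that add atoms: none
Why: Ullmann diaryl ether synthesis with the picolinic acid ligand tolerates ortho-substituted phenols and is helped by the ortho ester of the bromide; only O(b6) is free, so the ether oxygen is placed without ambiguity.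

Step 17
Reactants: 38 diaryl ether (two benzyl ethers, benzyl ester, ketal)
Product: 39 2-{[(3S,6'R)-6,8-dihydroxy-6'-methyl-1-oxo-3',4',5',6'-tetrahydrospiro[isochromane-3,2'-pyran]-5-yl]oxy}-4-methoxy-6-[(2-pentyl-1,3-dioxolan-2-yl)methyl]benzoic acid
Conditions: H2 (1 atm), Pd/C, EtOAc/THF, rt
Reagents that add atoms: none
Why: Hydrogenolysis cleaves both aryl benzyl ethers and the benzyl ester at once and leaves ketal, acylal and diaryl ether intact.

Step 18
Reactants: 39 seco acid
Product: 40 dioxolane ketal of the target depsidone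
Conditions: DCC, DMAP (cat.), CH2Cl2 (0.005 M), rt
Reagents that add atoms: none
Why: Carbodiimide (Steglich-type) lactonisation of the 2-aryloxybenzoic acid onto O(b1) closes the seven-membered ring; O(b3) is hydrogen-bonded to the lactone carbonyl and cannot reach the acid, and the masked ketone cannot divert the activated acid into an isocoumarin.

Step 19
Reactants: 40 dioxolane ketal of the target depsidone
Product: 41 CNP0301127.1
Conditions: 1 M aq. HCl, THF, rt
Reagents that add atoms: water, O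
Why: Acid hydrolysis of the dioxolane releases the ketone, while the spiro-acylal already has its thermodynamic configuration and should be returned unchanged.

## Compound list

1 | ethyl 2-formylpropanoate | CCOC(=O)C(C)C=O | starting material
2 | ethyl (E)-3-[(4-methoxybenzyl)oxy]-2-methylacrylate | CCOC(=O)/C(C)=C/OCc1ccc(OC)cc1 | intermediate
3 | (E)-3-[(4-methoxybenzyl)oxy]-2-methylacrylic acid | OC(=O)/C(C)=C/OCc1ccc(OC)cc1 | intermediate
4 | tert-butyl acetate | CC(=O)OC(C)(C)C | starting material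
5 | (E)-1-(imidazol-1-yl)-3-[(4-methoxybenzyl)oxy]-2-methylprop-2-en-1-one (acyl imidazole) | O=C(/C(C)=C/OCc1ccc(OC)cc1)n1ccnc1 | intermediate (not isolated)
6 | lithium enolate of tert-butyl acetate | [Li]OC(=C)OC(C)(C)C | intermediate (not isolated)
7 | tert-butyl (E)-5-[(4-methoxybenzyl)oxy]-4-methyl-3-oxopent-4-enoate | CC(C)(C)OC(=O)CC(=O)/C(C)=C/OCc1ccc(OC)cc1 | intermediate
8 | tert-butyl (E)-2-diazo-5-[(4-methoxybenzyl)oxy]-4-methyl-3-oxopent-4-enoate | CC(C)(C)OC(=O)C(=[N+]=[N-])C(=O)/C(C)=C/OCc1ccc(OC)cc1 | intermediate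
9 | acetylene | C#C | starting material
10 | lithium acetylide | [Li]C#C | intermediate (not isolated)
11 | lithium ethynolate | [Li]OC#C | intermediate (not isolated)
12 | (triisopropylsilyloxy)ethyne | C#CO[Si](C(C)C)(C(C)C)C(C)C | intermediate
13 | tert-butyl (E)-2-carbonyl-4-[(4-methoxybenzyl)oxy]-3-methylbut-3-enoate (vinylketene) | O=C=C(C(=O)OC(C)(C)C)/C(C)=C/OCc1ccc(OC)cc1 | intermediate (not isolated)
14 | tert-butyl 1-[(E)-1-[(4-methoxybenzyl)oxy]prop-1-en-2-yl]-4-oxo-2-(triisopropylsilyloxy)cyclobut-2-ene-1-carboxylate | O=C1C=C(O[Si](C(C)C)(C(C)C)C(C)C)C1(C(=O)OC(C)(C)C)/C(C)=C/OCc1ccc(OC)cc1 | intermediate (not isolated)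
15 | tert-butyl (2Z)-2-[(E)-1-[(4-methoxybenzyl)oxy]prop-1-en-2-yl]-5-oxo-3-(triisopropylsilyloxy)penta-2,4-dienoate (dienylketene) | O=C=C/C(O[Si](C(C)C)(C(C)C)C(C)C)=C(C(=O)OC(C)(C)C)\C(C)=C\OCc1ccc(OC)cc1 | intermediate (not isolated)
16 | tert-butyl 3-[(4-methoxybenzyl)oxy]-2-methyl-4-oxo-6-(triisopropylsilyloxy)cyclohexa-1,5-diene-1-carboxylate | O=C1C=C(O[Si](C(C)C)(C(C)C)C(C)C)C(C(=O)OC(C)(C)C)=C(C)C1OCc1ccc(OC)cc1 | intermediate (not isolated)
17 | tert-butyl 4-hydroxy-3-[(4-methoxybenzyl)oxy]-2-methyl-6-(triisopropylsilyloxy)benzoate | CC(C)(C)OC(=O)c1c(C)c(OCc2ccc(OC)cc2)c(O)cc1O[Si](C(C)C)(C(C)C)C(C)C | intermediate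
18 | tert-butyl 4,6-dihydroxy-3-[(4-methoxybenzyl)oxy]-2-methylbenzoate | CC(C)(C)OC(=O)c1c(C)c(OCc2ccc(OC)cc2)c(O)cc1O | intermediate (not isolated)
19 | tert-butyl 4,6-bis(benzyloxy)-3-[(4-methoxybenzyl)oxy]-2-methylbenzoate | CC(C)(C)OC(=O)c1c(C)c(OCc2ccc(OC)cc2)c(OCc2ccccc2)cc1OCc1ccccc1 | intermediate
20 | (R)-propylene oxide | C[C@@H]1CO1 | starting material
21 | ethyl propiolate | CCOC(=O)C#C | starting material
22 | ethyl 3-lithiopropiolate | CCOC(=O)C#C[Li] | intermediate (not isolated)
23 | ethyl (R)-5-hydroxyhex-2-ynoate | CCOC(=O)C#CC[C@@H](C)O | intermediate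
24 | ethyl (R)-5-hydroxyhexanoate | CCOC(=O)CCC[C@@H](C)O | intermediate (not isolated)
25 | (R)-6-methyltetrahydro-2H-pyran-2-one | C[C@@H]1CCCC(=O)O1 | intermediate
26 | {3,5-bis(benzyloxy)-2-(tert-butoxycarbonyl)-6-[(4-methoxybenzyl)oxy]phenyl}methyllithium | CC(C)(C)OC(=O)c1c(C[Li])c(OCc2ccc(OC)cc2)c(OCc2ccccc2)cc1OCc1ccccc1 | intermediate (not isolated)
27 | tert-butyl 4,6-bis(benzyloxy)-2-[(6R)-6-hydroxy-2-oxoheptyl]-3-[(4-methoxybenzyl)oxy]benzoate | CC(C)(C)OC(=O)c1c(CC(=O)CCC[C@@H](C)O)c(OCc2ccc(OC)cc2)c(OCc2ccccc2)cc1OCc1ccccc1 | intermediate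
28 | 4,6-bis(benzyloxy)-3-hydroxy-2-[(6R)-6-hydroxy-2-oxoheptyl]benzoic acid | OC(=O)c1c(CC(=O)CCC[C@@H](C)O)c(O)c(OCc2ccccc2)cc1OCc1ccccc1 | intermediate (not isolated)
29 | (3S,6'R)-6,8-bis(benzyloxy)-5-hydroxy-6'-methyl-3',4',5',6'-tetrahydrospiro[isochromane-3,2'-pyran]-1-one | c1ccccc1COc1cc(OCc2ccccc2)c2c(c1O)C[C@]1(CCC[C@@H](C)O1)OC2=O | intermediate
30 | 1-bromo-3-methoxy-5-methylbenzene | COc1cc(C)cc(Br)c1 | starting material
31 | 1-bromo-2-iodo-5-methoxy-3-methylbenzene | COc1cc(C)c(I)c(Br)c1 | intermediate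
32 | (2-bromo-4-methoxy-6-methylphenyl)magnesium chloride | COc1cc(C)c([Mg]Cl)c(Br)c1 | intermediate (not isolated)
33 | benzyl 2-bromo-4-methoxy-6-methylbenzoate | COc1cc(C)c(C(=O)OCc2ccccc2)c(Br)c1 | intermediate
34 | N-methoxy-N-methylhexanamide | CCCCCC(=O)N(C)OC | starting material
35 | {2-[(benzyloxy)carbonyl]-3-bromo-5-methoxyphenyl}methyllithium | COc1cc(C[Li])c(C(=O)OCc2ccccc2)c(Br)c1 | intermediate (not isolated)
36 | benzyl 2-bromo-4-methoxy-6-(2-oxoheptyl)benzoate | CCCCCC(=O)Cc1cc(OC)cc(Br)c1C(=O)OCc1ccccc1 | intermediate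
37 | benzyl 2-bromo-4-methoxy-6-[(2-pentyl-1,3-dioxolan-2-yl)methyl]benzoate | CCCCCC1(Cc2cc(OC)cc(Br)c2C(=O)OCc2ccccc2)OCCO1 | intermediate
38 | benzyl 2-{[(3S,6'R)-6,8-bis(benzyloxy)-6'-methyl-1-oxo-3',4',5',6'-tetrahydrospiro[isochromane-3,2'-pyran]-5-yl]oxy}-4-methoxy-6-[(2-pentyl-1,3-dioxolan-2-yl)methyl]benzoate | CCCCCC1(OCCO1)Cc1cc(OC)cc(Oc2c(OCc3ccccc3)cc(OCc3ccccc3)c3c2C[C@]2(CCC[C@@H](C)O2)OC3=O)c1C(=O)OCc1ccccc1 | intermediate
39 | 2-{[(3S,6'R)-6,8-dihydroxy-6'-methyl-1-oxo-3',4',5',6'-tetrahydrospiro[isochromane-3,2'-pyran]-5-yl]oxy}-4-methoxy-6-[(2-pentyl-1,3-dioxolan-2-yl)methyl]benzoic acid | CCCCCC1(OCCO1)Cc1cc(OC)cc(Oc2c(O)cc(O)c3c2C[C@]2(CCC[C@@H](C)O2)OC3=O)c1C(=O)O | intermediate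
40 | dioxolane ketal of the target (depsidone 41 with the side-chain C=O replaced by a 1,3-dioxolane-2,2-diyl group) | CCCCCC1(OCCO1)Cc1cc(OC)cc2c1C(=O)Oc1cc(O)c3c(c1O2)C[C@]1(CCC[C@@H](C)O1)OC3=O | intermediate
41 | CNP0301127.1: depsidone with 2-oxoheptyl at a1 and OMe at a3 on ring A, OH at b3 on ring B, and the (3S) spiro-acylal δ-lactone fused at b4/b5 whose tetrahydropyran carries a (6'R) methyl group | CCCCCC(=O)Cc1cc(OC)cc2c1C(=O)Oc1cc(O)c3c(c1O2)C[C@]1(CCC[C@@H](C)O1)OC3=O | target

## Totals and risks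

Total step count: 19. Longest linear sequence: 12 steps (steps 1–4, 6, 7, 10, 11, 16–19).

**Risk 1, step 6 (labelled as a new method).** The ester-bearing vinylketene may be captured through its ester carbonyl in a hetero-[4+2] sense, may dimerise, or the ring-opened dienylketene may close onto the ester oxygen instead of the alkene. The fallback uses the established form of the same cascade, with hydrogen on the diazo carbon, and adds the carboxyl afterwards. It sets out from acid 3 and comes back at 19.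
- Isobutyl chloroformate and N-methylmorpholine should convert 3 into isobutyl carbonic (E)-3-[(4-methoxybenzyl)oxy]-2-methylacrylic anhydride F1, and diazomethane should give (E)-1-diazo-4-[(4-methoxybenzyl)oxy]-3-methylbut-3-en-2-one F2.
- Irradiation of F2 with 12 and heating (the known benzannulation of α-diazo enones) should pass through the vinylketene (E)-4-[(4-methoxybenzyl)oxy]-3-methylbuta-1,3-dien-1-one F3, the cyclobutenone 4-[(E)-1-[(4-methoxybenzyl)oxy]prop-1-en-2-yl]-3-(triisopropylsilyloxy)cyclobut-2-en-1-one F4, the dienylketene (3E,5E)-6-[(4-methoxybenzyl)oxy]-5-methyl-3-(triisopropylsilyloxy)hexa-1,3,5-trien-1-one F5 and the dienone 6-[(4-methoxybenzyl)oxy]-5-methyl-3-(triisopropylsilyloxy)cyclohexa-2,4-dien-1-one F6 to 2-[(4-methoxybenzyl)oxy]-3-methyl-5-(triisopropylsilyloxy)phenol F7.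
- TBAF, then BnBr and K2CO3, should lead through 4-[(4-methoxybenzyl)oxy]-5-methylbenzene-1,3-diol F8 to 1,5-bis(benzyloxy)-2-[(4-methoxybenzyl)oxy]-3-methylbenzene F9.
- NBS should brominate the position between the methyl group and a benzyloxy group (para to the other benzyloxy group) to give 1,5-bis(benzyloxy)-4-bromo-2-[(4-methoxybenzyl)oxy]-3-methylbenzene F10.
- Bromine–lithium exchange with n-BuLi at −78 °C should give {2,4-bis(benzyloxy)-5-[(4-methoxybenzyl)oxy]-6-methylphenyl}lithium F11, which Boc2O traps as tert-butyl ester 19.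

**Risk 2, step 16.** The phenol is flanked on both sides, so C–O coupling may be slow, and at 90 °C under base the bromide may be reduced or the benzyl ester attacked. The fallback inverts the polarity of ring A and forms the ether oxidatively near room temperature without a strong base. It sets out from bromide 37 and comes back at 38.
- Miyaura borylation (B2pin2, Pd(dppf)Cl2, KOAc, dioxane, 90 °C) should give benzyl 4-methoxy-2-[(2-pentyl-1,3-dioxolan-2-yl)methyl]-6-(4,4,5,5-tetramethyl-1,3,2-dioxaborolan-2-yl)benzoate F12.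
- Chan–Lam coupling of F12 with phenol 29 (Cu(OAc)2, pyridine, 4 Å molecular sieves, air, MeCN, rt to 50 °C) should give diaryl ether 38.

**Risk 3, step 5.** Lithium acetylide may disproportionate before it is oxidised, or the parent ynolate may be silylated on carbon to give a silylketene. The fallback changes the oxygenated ethyne to one made without an ynolate. It sets out from diazo ester 8 and comes back at 19.
- Benzyl alcohol, KH and trichloroethylene should give benzyl (E)-1,2-dichlorovinyl ether F13; n-BuLi (2.2 equiv, −78 °C) should give lithium (benzyloxy)acetylide F14, and methanol should protonate it to benzyloxyethyne F15.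
- Irradiation of 8 with F15 under the conditions of step 6 (excess F15 is evaporated before the thermal stage, because benzyl ynol ethers rearrange on heating) should pass through vinylketene 13, tert-butyl 2-(benzyloxy)-1-[(E)-1-[(4-methoxybenzyl)oxy]prop-1-en-2-yl]-4-oxocyclobut-2-ene-1-carboxylate F16, tert-butyl (2Z)-3-(benzyloxy)-2-[(E)-1-[(4-methoxybenzyl)oxy]prop-1-en-2-yl]-5-oxopenta-2,4-dienoate F17 and tert-butyl 6-(benzyloxy)-3-[(4-methoxybenzyl)oxy]-2-methyl-4-oxocyclohexa-1,5-diene-1-carboxylate F18 to tert-butyl 6-(benzyloxy)-4-hydroxy-3-[(4-methoxybenzyl)oxy]-2-methylbenzoate F19.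
- O-Benzylation of F19 (BnBr, K2CO3, DMF) gives 19.

## Further compounds

F1 | step 6 | isobutyl carbonic (E)-3-[(4-methoxybenzyl)oxy]-2-methylacrylic anhydride | CC(C)COC(=O)OC(=O)/C(C)=C/OCc1ccc(OC)cc1
F2 | step 6 | (E)-1-diazo-4-[(4-methoxybenzyl)oxy]-3-methylbut-3-en-2-one | [N-]=[N+]=CC(=O)/C(C)=C/OCc1ccc(OC)cc1
F3 | step 6 | (E)-4-[(4-methoxybenzyl)oxy]-3-methylbuta-1,3-dien-1-one | O=C=C/C(C)=C/OCc1ccc(OC)cc1
F4 | step 6 | 4-[(E)-1-[(4-methoxybenzyl)oxy]prop-1-en-2-yl]-3-(triisopropylsilyloxy)cyclobut-2-en-1-one | O=C1C=C(O[Si](C(C)C)(C(C)C)C(C)C)C1/C(C)=C/OCc1ccc(OC)cc1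
F5 | step 6 | (3E,5E)-6-[(4-methoxybenzyl)oxy]-5-methyl-3-(triisopropylsilyloxy)hexa-1,3,5-trien-1-one | O=C=C/C(O[Si](C(C)C)(C(C)C)C(C)C)=C\C(C)=C\OCc1ccc(OC)cc1
F6 | step 6 | 6-[(4-methoxybenzyl)oxy]-5-methyl-3-(triisopropylsilyloxy)cyclohexa-2,4-dien-1-one | O=C1C=C(O[Si](C(C)C)(C(C)C)C(C)C)C=C(C)C1OCc1ccc(OC)cc1
F7 | step 6 | 2-[(4-methoxybenzyl)oxy]-3-methyl-5-(triisopropylsilyloxy)phenol | Cc1cc(O[Si](C(C)C)(C(C)C)C(C)C)cc(O)c1OCc1ccc(OC)cc1
F8 | step 6 | 4-[(4-methoxybenzyl)oxy]-5-methylbenzene-1,3-diol | Cc1cc(O)cc(O)c1OCc1ccc(OC)cc1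
F9 | step 6 | 1,5-bis(benzyloxy)-2-[(4-methoxybenzyl)oxy]-3-methylbenzene | Cc1cc(OCc2ccccc2)cc(OCc2ccccc2)c1OCc1ccc(OC)cc1
F10 | step 6 | 1,5-bis(benzyloxy)-4-bromo-2-[(4-methoxybenzyl)oxy]-3-methylbenzene | Cc1c(Br)c(OCc2ccccc2)cc(OCc2ccccc2)c1OCc1ccc(OC)cc1
F11 | step 6 | {2,4-bis(benzyloxy)-5-[(4-methoxybenzyl)oxy]-6-methylphenyl}lithium | Cc1c([Li])c(OCc2ccccc2)cc(OCc2ccccc2)c1OCc1ccc(OC)cc1
F12 | step 16 | benzyl 4-methoxy-2-[(2-pentyl-1,3-dioxolan-2-yl)methyl]-6-(4,4,5,5-tetramethyl-1,3,2-dioxaborolan-2-yl)benzoate | CCCCCC1(Cc2cc(OC)cc(B3OC(C)(C)C(C)(C)O3)c2C(=O)OCc2ccccc2)OCCO1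
F13 | step 5 | benzyl (E)-1,2-dichlorovinyl ether | Cl/C=C(/Cl)OCc1ccccc1
F14 | step 5 | lithium (benzyloxy)acetylide | [Li]C#COCc1ccccc1
F15 | step 5 | benzyloxyethyne | C#COCc1ccccc1
F16 | step 5 | tert-butyl 2-(benzyloxy)-1-[(E)-1-[(4-methoxybenzyl)oxy]prop-1-en-2-yl]-4-oxocyclobut-2-ene-1-carboxylate | O=C1C=C(OCc2ccccc2)C1(C(=O)OC(C)(C)C)/C(C)=C/OCc1ccc(OC)cc1
F17 | step 5 | tert-butyl (2Z)-3-(benzyloxy)-2-[(E)-1-[(4-methoxybenzyl)oxy]prop-1-en-2-yl]-5-oxopenta-2,4-dienoate | O=C=C/C(OCc1ccccc1)=C(C(=O)OC(C)(C)C)\C(C)=C\OCc1ccc(OC)cc1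
F18 | step 5 | tert-butyl 6-(benzyloxy)-3-[(4-methoxybenzyl)oxy]-2-methyl-4-oxocyclohexa-1,5-diene-1-carboxylate | O=C1C=C(OCc2ccccc2)C(C(=O)OC(C)(C)C)=C(C)C1OCc1ccc(OC)cc1
F19 | step 5 | tert-butyl 6-(benzyloxy)-4-hydroxy-3-[(4-methoxybenzyl)oxy]-2-methylbenzoate | CC(C)(C)OC(=O)c1c(C)c(OCc2ccc(OC)cc2)c(O)cc1OCc1ccccc1
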